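Readings and results were computed from invented constants; scatter was added.

The easy step is to divide what has reacted by the time it took.

common to all: solid substrate 37 mM; acid 0.111 mM
- eta: scavenger 0.75 equiv (fed, over 80 s); run made earlier
- beta: scavenger 3 equiv (fed, over 80 s); run made earlier
- flask: scavenger 1.50 equiv (fed, over 80 s); time 3.0 min

| run | time / min | solid substrate / % | target / % |
|---|---|---|---|
| eta | 0.500 | 96 | 7 |
| eta | 1.00 | 92 | 10 |
| eta | 1.33 | 91 | 12 |
| eta | 2.00 | 80 | 21 |
| eta | 2.50 | 74 | 24 |
| beta | 0.200 | 98 | 2 |
| beta | 0.667 | 93 | 7 |
| beta | 1.00 | 93 | 11 |
| beta | 1.50 | 86 | 15 |
| beta | 2.50 | 78 | 22 |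

(each reading ± 1.5 percentage points)

- acid is the free proton; pH is minus the decimal logarithm of its molar concentration
- as a solid, counted per litre of solution: solid substrate
- what was read earlier has a scatter of 1.5 percentage points, one standard deviation
- at the start none of the solid substrate is in solution
- what has only dissolved of solid substrate counts as not reacted

* part of the solid substrate that has reacted (what has only dissolved counts as not reacted) at 3.0 min
* pH of the solution at 3.0 min

After 2.50 min the eta run holds 24% target on 0.75 equiv scavenger, and the beta run 22% on 3 equiv. Their mean is 23.0%, a reading with a scatter of its own.

Two chemists read that mean differently. The first holds that a fixed concentration reacts each minute: 3.40 mM min⁻¹, which she calls the supply, the concentration of solid substrate turned into target per minute whatever c(solid substrate) was charged; this is a zero-order rate. Over 3.0 min it makes 10.2 mM, which is 27.6% of the charge and 92.0 times the charged c(acid).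

The second holds that a fixed share reacts each minute, first-order, at 0.105 min⁻¹. That gives 27.0%.

The two answers lie 0.68 percentage points apart, less than the scatter of one reading, so this flask barely parts them. They part on the charge. I side with the first.

The forecast, on the first side too, says 28% and pH 2, calling the rate “zero order, limited by dissolution”.

The flask gives 28.3% and pH 3.31, with acid at 445% of its charge beside 28.3% target.

    solid substrate ⇌ starting material, rate k1*(cs1 - [starting material]) while solid is left; crystals form when [starting material] > cs1 (solubility = 15.0 mM, k = 0.233 min⁻¹)
    weak acid ⇌ conjugate base + acid, settled at all times (K = 1.30 × 10⁻⁴ M)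
    weak acid + scavenger → scavenged by-product (k = 49.7 M⁻¹ min⁻¹)
    starting material → weak acid + target (k = 0.0663 min⁻¹)
    starting material + weak acid → side product (k = 10.6 M⁻¹ min⁻¹)
    starting material + weak acid ⇌ idle adduct, settled at all times (K = 11.0 M⁻¹)
    starting material + acid → weak acid + acid + target (k = 5.95 × 10⁵ M⁻¹ min⁻¹)

The second view has a share that stays put when the charge moves, and that holds for this flask to within 5 points over a limited range of charges: the answer has moved by that much at 31.5 mM below and 44.9 mM above. The neighbour, charged with 22 mM of solid substrate, lies outside that range. There the fixed share still says 27.0%, while the supply over the same time says 46.4%. The neighbour gives 47.6%. It ends with 52% of its charge still there, solid or dissolved.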